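## Analysis of the target

The target is a 1,14-diaryltetradecane: an unbranched, saturated chain of fourteen methylene carbons (C1 to C14) joins ring A at a1 through C1 to ring B at b1 through C14. Ring A is a resorcinol monomethyl ether with the hydroxyl at a3 and the methoxy group at a5, and ring B is a free resorcinol with hydroxyls at b3 and b5, so that on each ring the chain and the two oxygens stand in a 1,3,5 relationship. There is no stereocentre and no unsaturation outside the arenes, and the single O-methyl group removes any usable symmetry between the two ends. The sensitive sites are the three free phenols on electron-rich rings, which oxidise in hot aerated base and are open to electrophilic attack, and the aryl methyl ether, which must outlive every deprotection and so rules out a final Lewis-acid ether cleavage. The difficulty is one of differentiation and of bond construction at awkward positions: one oxygen out of four is methylated, the tether has no functional handle, and each aryl–alkyl bond lies meta to two oxygens, where electrophilic substitution does not place carbon. The strategy rests on ring B having the alternating oxygen pattern of a folded tetraketide: b1 can be drawn at the carboxyl oxidation level and b3 and b5 as ketone carbons. C1 to C14 together with b1 then form a pentadecanoyl unit, and b2 to b6 are the backbone carbons C2 to C6 of a six-carbon 3,5-diketo ester whose ester carbon is lost at the end.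

## Retrosynthetic reasoning

**16 from 15.** The free hydroxyl at a3 is traced back to a benzyl ether. Benzyl is chosen because it withstands amide bases, organozinc reagents and hot alkali, and it is removed by neutral catalytic hydrogenolysis, which leaves the methyl ether at a5 alone. The methyl/hydrogen distinction on ring A is thus carried unchanged from the first compound of the route.

**15 from 13 (through 14).** A carboxyl carbon is added back at b2. This is the ester carbon left over from the ring construction, and its removal is easy because b2 is ortho and para to the two hydroxyls. Forward, the ester 13 is saponified to the acid 14, which loses its carboxyl group by ipso protonation.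

**13 from 7 and 10 (through 11 and 12).** Both ring bonds at b1, b1–b2 and b1–b6, are cut. The cut is made here because b1 is the only ring B carbon attached to the chain, and opening both of its ring bonds turns it into an acyl carbon. Ring B then comes from the N-methoxy-N-methylamide 7 and the diketo ester 10, with the oxygens at b3 and b5 arriving as the two ketones of 10. This gives three things: no aryl–alkyl coupling at ring B, no protecting groups on ring B, and no regiochemical question for its hydroxyls. Forward, the trianion 11 must be acylated at its terminal carbon by 7, and the triketo ester 12 must close by the aldol mode, not the Claisen or lactone modes.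

**10 from 8 (through 9).** The diketo ester is traced to the acylated pyranedione 8. Forward, the lactone is opened by alcoholysis and the extra acetyl group is removed by retro-Claisen cleavage.

**7 from 2 and 5 (through 6).** The aryl–alkyl bond a1–C1 is cut. Ring A is thereby taken from an aryl bromide that already has the 1,3,5 pattern and the O-methyl differentiation, and the whole chain from one bifunctional C15 piece. Forward, the organozinc 6 made from the bromo amide 5 is coupled with the aryl bromide 2 in a Negishi reaction. The N-methoxy-N-methylamide is inert to organozinc reagents, so the acyl donor for the key step is already in place.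

**5 from 3 (through 4), and 2 from 1.** These are functional group changes only. The bromo acid 3 is converted through its acyl imidazolide 4 into the amide 5, and the bromophenol 1 is O-benzylated to 2.

## Alternatives that were turned down

**Alternative 1:** Late twofold meta C–H hydroxylation.
- Disconnection: the C–O bonds at a3 and b5 are cut. The precursor is triisopropyl{3-[14-(3-methoxyphenyl)tetradecyl]phenoxy}silane A2, in which each ring has only one oxygen.
- Forward key step: A2 is borylated with [Ir(OMe)(cod)]2, 4,4'-di-tert-butyl-2,2'-bipyridine and B2pin2 at the position meta to both substituents on each ring, and KHSO5 is then added to the same flask. This gives 3-methoxy-5-{14-[3-hydroxy-5-(triisopropylsilyloxy)phenyl]tetradecyl}phenol A1 as the product of the key step. Desilylation of A1 then gives the target.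
- For: steric control of borylation in 1,3-disubstituted benzenes is dependable, both rings are oxidised in one operation, and no strong base or cryogenic step is needed. On mildness and on late-stage economy it is stronger than the chosen route.
- Against: two independent C–H functionalisations must both go to completion at the right carbon. Methoxy is small, so some borylation next to it is plausible, and a positional isomer of a waxy long-chain phenol would be very hard to remove. A2 also needs two different aryl groups placed on a C14 linker, which means two aryl–alkyl couplings on a differentiated or statistically used linker. The step count ends up similar.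
- Comparison: the chosen route fixes every oxygen position by constitution, through the ketones of 10 and the purchased pattern of 1, where this alternative relies on selectivity.

**Alternative 2:** Thiophene as the central four carbons of the chain.
- Disconnection: bonds C5–C6 and C9–C10 are cut, and C6 to C9 come from thiophene A4.
- Forward key step: A4 is lithiated with n-BuLi and alkylated with 1-(benzyloxy)-3-(5-bromopentyl)-5-methoxybenzene A5 at one alpha position. The ring is then lithiated again at the other alpha position in the same flask and alkylated with 1,3-bis(benzyloxy)-5-(5-bromopentyl)benzene A6 to give 2-{5-[3-(benzyloxy)-5-methoxyphenyl]pentyl}-5-{5-[3,5-bis(benzyloxy)phenyl]pentyl}thiophene A3 as the product of the key step. Raney Ni then removes sulfur from A3 and saturates the four carbons, and the benzyl ethers are hydrogenolysed.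
- For: it is convergent, and every oxygen pattern is purchased, so on regiochemical certainty it equals the chosen route. The final reduction may do several jobs at once.
- Against: A5 and A6 each need their own aryl–alkyl bond construction and chain adjustment, so the count is roughly twice that of the chosen route. Alkylation of thienyllithiums with unactivated primary bromides is slow and competes with elimination, the second time more so. Desulfurisation needs a large excess of Raney Ni, and sulfur residues poison palladium.
- Comparison: the chosen route makes one aryl–alkyl bond by coupling and takes the whole chain from the single commercial compound 3.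

**Alternative 3:** Ring A built as a cyclohexane-1,3-dione and aromatised late.
- Disconnection: ring A is opened at a1–a6 and a4–a5. It comes from (E)-18-[3,5-bis(benzyloxy)phenyl]octadec-3-en-2-one A8 and dimethyl malonate A9.
- Forward key step: the sodium enolate of A9 adds to the enone carbon of A8 that becomes a1 (Michael addition), and the methyl ketone enolate closes onto a malonate ester (Claisen closure). The product is 5-{14-[3,5-bis(benzyloxy)phenyl]tetradecyl}cyclohexane-1,3-dione A7 after saponification and decarboxylation in the same flask. The two equivalent carbonyls of A7 give one mono enol ether, 5-{14-[3,5-bis(benzyloxy)phenyl]tetradecyl}-3-methoxycyclohex-2-en-1-one A10. Dehydrogenation of A10 to the arene and debenzylation then give the target.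
- For: the mono-O-methyl pattern follows from symmetry, with no specialised bromophenol. The ring-forming step needs only alkoxide base and is easy to scale. On both points it is stronger than the chosen route.
- Against: ring B must still be joined to the chain by an aryl–alkyl coupling, and the chain must then be extended to the enone A8. The dehydrogenation of A10 needs halogen-based or high-temperature conditions that threaten the electron-rich bis(benzyloxy) ring and the benzyl ethers. The sequence is clearly longer.
- Comparison: the chosen route builds ring B, not ring A, from acyclic carbonyl precursors. There the construction removes a coupling and all ring B protecting groups, and the aromatisation is a spontaneous dehydration that needs no oxidant.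

Key step: step 5

Remark on the chemistry: compounds 1, 3 and 8 are taken to be catalogue compounds. Ring atoms are labelled a1 (chain), a3 (OH), a5 (OMe) on ring A and b1 (chain), b3 and b5 (OH) on ring B.

## Route

Step 1
Reactants: 1 3-bromo-5-methoxyphenol
Product: 2 1-(benzyloxy)-3-bromo-5-methoxybenzene
Conditions: BnBr, K2CO3, DMF, rt
Reagents that add atoms: benzyl bromide, BrCc1ccccc1
Why: Williamson ether synthesis: the phenoxide formed with K2CO3 displaces bromide from the benzylic halide by SN2, and the aryl bromide is inert under these conditions. The benzyl ether later withstands organozinc reagents, LiN(iPr)2 and hot KOH.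

Step 2
Reactants: 3 15-bromopentadecanoic acid
Product: 5 15-bromo-N-methoxy-N-methylpentadecanamide, via 1-(15-bromopentadecanoyl)-1H-imidazole 4 (not isolated)
Conditions: 1,1'-carbonyldiimidazole, CH2Cl2, rt; then MeNH(OMe)·HCl, rt
Reagents that add atoms: N,O-dimethylhydroxylamine hydrochloride, CNOC.Cl
Why: Amide formation through an acyl imidazolide: 1,1'-carbonyldiimidazole activates the acid with loss of CO2, and the imidazolide is aminolysed by the hydroxylamine, whose hydrochloride is neutralised by the imidazole set free. The primary bromide does not react with these weak nucleophiles at room temperature.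

Step 3
Reactants: 5 15-bromo-N-methoxy-N-methylpentadecanamide; 2 1-(benzyloxy)-3-bromo-5-methoxybenzene
Product: 7 N-methoxy-N-methyl-15-[3-(benzyloxy)-5-methoxyphenyl]pentadecanamide, via bromo{15-[methoxy(methyl)amino]-15-oxopentadecyl}zinc 6 (not isolated)
Conditions: Zn dust, I2 (5 mol%), DMA, 80 °C; then 2, Pd(OAc)2 (2 mol%), SPhos (4 mol%), THF, rt to 50 °C
Reagents that add atoms: none
Why: Negishi coupling: iodine-activated zinc inserts into the primary C–Br bond in the polar amide solvent to give 6, which does not attack the N-methoxy-N-methylamide. Pd(OAc)2 is reduced in the flask to zerovalent palladium, and the bulky, electron-rich SPhos ligand makes reductive elimination of the a1–C1 bond faster than β-hydride elimination.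

Step 4
Reactants: 8 dehydroacetic acid (3-acetyl-6-methyl-2H-pyran-2,4(3H)-dione)
Product: 10 methyl 3,5-dioxohexanoate, via methyl 2-acetyl-3,5-dioxohexanoate 9 (not isolated)
Conditions: Mg(OMe)2 (2 equiv, commercial solution in MeOH), MeOH, reflux; then cold dil. HCl
Reagents that add atoms: methanol, CO; magnesium dimethoxide, C[O-].[Mg+2].[O-]C
Why: Alcoholysis of the acylated pyranedione followed by retro-Claisen deacetylation: methoxide should open the lactone to the magnesium chelate of 9 and then cleave the acetyl group from the triply activated carbon as methyl acetate. Chelation of the remaining 3,5-dicarbonyl unit by magnesium should protect 10 from further cleavage.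

Step 5
Reactants: 10 methyl 3,5-dioxohexanoate; 7 N-methoxy-N-methyl-15-[3-(benzyloxy)-5-methoxyphenyl]pentadecanamide
Product: 13 methyl 2-{14-[3-(benzyloxy)-5-methoxyphenyl]tetradecyl}-4,6-dihydroxybenzoate, via trilithium 1-methoxy-1,3,5-trioxohexane-2,4,6-triide 11 (not isolated), via methyl 21-[3-(benzyloxy)-5-methoxyphenyl]-3,5,7-trioxohenicosanoate 12 (not isolated)
Conditions: 10 (2.0 equiv), LiN(iPr)2 (6.2 equiv, commercial solution), THF, −78 to 0 °C; then 7 (1.0 equiv), THF, 0 °C to rt; cold dil. HCl; then KHCO3/K2CO3 buffer (pH about 9.5), H2O/THF/MeOH, rt; dil. HCl
Reagents that add atoms: none
Why: Three equivalents of LiN(iPr)2 per molecule of 10 remove one proton from each doubly activated methylene and then one from the methyl group, so 11 carries its least stabilised and most nucleophilic carbanion on the terminal carbon, and this carbon adds to the amide carbonyl of 7 to form bond b1–b6 (Weinreb ketone synthesis applied to a β-polycarbonyl polyanion). The N-methoxy oxygen and the alkoxide hold lithium in a five-membered chelate, so the tetrahedral adduct lasts until the acid quench; no second addition can occur and the acidic product 12 is never present beside unreacted 11. In the buffer of pH about 9.5, 12 is ionised at its doubly activated methylenes, and the carbon between ester and ketone (C2 of the ester chain, later b2) attacks the alkyl ketone at C7 (later b1), forming bond b1–b2 and closing ring B; this six-membered intramolecular aldol addition can be written as 6-(enolexo)-exo-trig through the ester enolate. Loss of water and enolisation of the two remaining ring ketones give the aromatic resorcylate and make the sequence irreversible; the closest known reaction type is the biomimetic aldol cyclisation of 3,5,7-triketo esters to β-resorcylates. No stereocentre is formed. The step needs site selectivity in the acylation, which the charge distribution of 11 secures, and it needs the aldol mode of closure to win over Claisen closure of C6 onto the ester and over lactonisation to a pyranone: the dialkyl ketone at C7 is a better electrophile than the ester, mild aqueous base does not produce the highly charged species that Claisen closure requires, and the simple ketone methylene at C8 is not ionised at this pH, so the regioisomeric aldol onto C3 is not expected. The benzyl ether, the methyl ether, ring A and the saturated chain offer neither an electrophilic site nor a proton acidic enough to interfere.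

Step 6
Reactants: 13 methyl 2-{14-[3-(benzyloxy)-5-methoxyphenyl]tetradecyl}-4,6-dihydroxybenzoate
Product: 15 5-{14-[3-(benzyloxy)-5-methoxyphenyl]tetradecyl}benzene-1,3-diol, via 2-{14-[3-(benzyloxy)-5-methoxyphenyl]tetradecyl}-4,6-dihydroxybenzoic acid 14 (not isolated)
Conditions: KOH, H2O/1,4-dioxane (degassed), reflux, Ar; then HCl to pH 2, 60 °C
Reagents that add atoms: none
Why: Ester saponification followed by protodecarboxylation of a β-resorcylic acid: hot KOH hydrolyses the hindered ester, and after acidification 14 is protonated at b2, which is ortho and para to the two hydroxyls, and loses CO2 on warming. The benzyl and methyl ethers are stable to both media, and exclusion of air protects the resorcinolate.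

Step 7
Reactants: 15 5-{14-[3-(benzyloxy)-5-methoxyphenyl]tetradecyl}benzene-1,3-diol
Product: 16 5-[14-(3-hydroxy-5-methoxyphenyl)tetradecyl]benzene-1,3-diol
Conditions: H2 (1 atm), Pd/C (10 wt%), EtOAc/MeOH, rt
Reagents that add atoms: none
Why: Hydrogenolysis of a benzyl aryl ether on Pd/C: the benzylic C–O bond is cleaved to the phenol and toluene under neutral conditions. The aryl methyl ether, the arenes and the saturated chain are not affected, so the target should be obtained with the a3 hydroxyl and a5 methoxy pattern set in compound 1.

## Compound list

1 | 3-bromo-5-methoxyphenol | COc1cc(O)cc(Br)c1 | starting material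
2 | 1-(benzyloxy)-3-bromo-5-methoxybenzene | COc1cc(OCc2ccccc2)cc(Br)c1 | intermediate
3 | 15-bromopentadecanoic acid | OC(=O)CCCCCCCCCCCCCCBr | starting material
4 | 1-(15-bromopentadecanoyl)-1H-imidazole | O=C(CCCCCCCCCCCCCCBr)n1ccnc1 | intermediate
5 | 15-bromo-N-methoxy-N-methylpentadecanamide | CON(C)C(=O)CCCCCCCCCCCCCCBr | intermediate
6 | bromo{15-[methoxy(methyl)amino]-15-oxopentadecyl}zinc | CON(C)C(=O)CCCCCCCCCCCCCC[Zn]Br | intermediate
7 | N-methoxy-N-methyl-15-[3-(benzyloxy)-5-methoxyphenyl]pentadecanamide | COc1cc(OCc2ccccc2)cc(CCCCCCCCCCCCCCC(=O)N(C)OC)c1 | intermediate
8 | dehydroacetic acid (3-acetyl-6-methyl-2H-pyran-2,4(3H)-dione) | CC(=O)C1C(=O)C=C(C)OC1=O | starting material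
9 | methyl 2-acetyl-3,5-dioxohexanoate | CC(=O)CC(=O)C(C(C)=O)C(=O)OC | intermediate
10 | methyl 3,5-dioxohexanoate | CC(=O)CC(=O)CC(=O)OC | intermediate
11 | trilithium 1-methoxy-1,3,5-trioxohexane-2,4,6-triide (2,4,6-trianion of 10) | [Li+].[Li+].[Li+].[CH2-]C(=O)[CH-]C(=O)[CH-]C(=O)OC | intermediate
12 | methyl 21-[3-(benzyloxy)-5-methoxyphenyl]-3,5,7-trioxohenicosanoate | COC(=O)CC(=O)CC(=O)CC(=O)CCCCCCCCCCCCCCc1cc(OC)cc(OCc2ccccc2)c1 | intermediate
13 | methyl 2-{14-[3-(benzyloxy)-5-methoxyphenyl]tetradecyl}-4,6-dihydroxybenzoate | COC(=O)c1c(O)cc(O)cc1CCCCCCCCCCCCCCc1cc(OC)cc(OCc2ccccc2)c1 | intermediate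
14 | 2-{14-[3-(benzyloxy)-5-methoxyphenyl]tetradecyl}-4,6-dihydroxybenzoic acid | OC(=O)c1c(O)cc(O)cc1CCCCCCCCCCCCCCc1cc(OC)cc(OCc2ccccc2)c1 | intermediate
15 | 5-{14-[3-(benzyloxy)-5-methoxyphenyl]tetradecyl}benzene-1,3-diol | COc1cc(OCc2ccccc2)cc(CCCCCCCCCCCCCCc2cc(O)cc(O)c2)c1 | intermediate
16 | 5-[14-(3-hydroxy-5-methoxyphenyl)tetradecyl]benzene-1,3-diol | COc1cc(O)cc(CCCCCCCCCCCCCCc2cc(O)cc(O)c2)c1 | target

## Step count and least certain steps

Total step count: 7. Longest linear sequence: 5 steps (steps 2, 3, 5, 6 and 7 from compound 3, or steps 1, 3, 5, 6 and 7 from compound 1).

**Step 5 (key step).**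
- What may go wrong: proton transfer instead of addition. The terminal carbanion of 11 is a very strong base and 7 has an enolisable methylene next to its carbonyl, so deprotonation would return 7 after the quench. Base-induced loss of the N-methoxy group from the amide is a related drain. The aggregated trilithium salt may also react slowly with the waxy amide in cold THF. In the ring closure, the lipophilic 12 may stay out of the aqueous phase, so closure is slow and lactonisation to a hydroxypyranone on acidification, or Claisen closure, gains ground.
- Fallback: it sets out from 7 and rejoins the route at 13 by way of 12. The nucleophile would be 2,2-dimethyl-6-(2-oxopropyl)-4H-1,3-dioxin-4-one F1, prepared by C-acetylation of the lithium dienolate of commercial 2,2,6-trimethyl-4H-1,3-dioxin-4-one with acetyl chloride. Two equivalents of LiN(iPr)2 in THF at −78 °C would convert F1 into dilithium 1-(2,2-dimethyl-4-oxo-4H-1,3-dioxin-6-yl)-2-oxopropane-1,3-diide F2. Acylation of F2 at its terminal carbon by 7 would give 6-{18-[3-(benzyloxy)-5-methoxyphenyl]-2,4-dioxooctadecyl}-2,2-dimethyl-4H-1,3-dioxin-4-one F3. Heating F3 in toluene with methanol at about 100 °C should expel acetone by retro-[4+2] fragmentation and set free the acylketene 21-[3-(benzyloxy)-5-methoxyphenyl]henicos-1-ene-1,3,5,7-tetrone F4. Trapping of F4 by methanol gives 12, which is then cyclised in homogeneous methanolic K2CO3 and acidified to 13. The nucleophile carries one charge fewer, the triketo ester is released under neutral conditions, and the cyclisation no longer depends on a two-phase medium.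

**Step 3.**
- What may go wrong: slow or incomplete insertion of zinc into the unactivated primary bromide, protonation of 6 by traces of moisture (reduction of the chain end), and β-hydride elimination or chain walking on palladium, which would give alkene and branched isomers that are hard to remove from a C15 chain.
- Fallback: it sets out from 2 and 5 and arrives directly at 7, so it makes no new compound and is entered as F0. It is a nickel-catalysed reductive cross-electrophile coupling (NiI2, 4,4'-di-tert-butyl-2,2'-bipyridine, NaI, Zn powder, N,N'-dimethylpropyleneurea, 60 °C). No organozinc reagent is prepared; the alkyl bromide enters as a radical at nickel while the aryl bromide adds oxidatively, so the insertion step that is most likely to fail is not needed.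

**Step 6.**
- What may go wrong: slow acyl–oxygen hydrolysis, because the ester is flanked by two ortho substituents and deactivated by the ortho and para phenoxides. Oxidative darkening of the resorcinolate in hot alkali and incomplete decarboxylation are further risks.
- Fallback: it sets out from 13 and returns at 15 through the same acid 14, so it makes no new compound and is entered as F0. The ester methyl group is removed by SN2 attack of iodide (LiI, pyridine, reflux, Ar), which is an alkyl–oxygen cleavage and is not slowed by the crowding at the carbonyl. Acidification and warming then decarboxylate 14. The aryl methyl ether at a5 is much less reactive towards iodide under these conditions.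

**Step 4.**
- What may go wrong: retro-Claisen cleavage at the wrong carbonyl, which would break the 3,5-dioxo chain into acetoacetate units, or incomplete deacetylation.
- Fallback: it sets out from 8 and returns at 10. Hot 90% H2SO4 (about 130 °C) deacetylates 8 to 4-hydroxy-6-methyl-2H-pyran-2-one F5. The lactone of F5 is then opened to 10 by Mg(OMe)2 in methanol at reflux. The deacetylation and the ring opening are thus separated, and the first is done in acid where retro-Claisen cleavage of the chain cannot occur.

## Further compounds

F1 | step 5 | 2,2-dimethyl-6-(2-oxopropyl)-4H-1,3-dioxin-4-one | CC(=O)CC1=CC(=O)OC(C)(C)O1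
F2 | step 5 | dilithium 1-(2,2-dimethyl-4-oxo-4H-1,3-dioxin-6-yl)-2-oxopropane-1,3-diide | [Li+].[Li+].[CH2-]C(=O)[CH-]C1=CC(=O)OC(C)(C)O1
F3 | step 5 | 6-{18-[3-(benzyloxy)-5-methoxyphenyl]-2,4-dioxooctadecyl}-2,2-dimethyl-4H-1,3-dioxin-4-one | COc1cc(OCc2ccccc2)cc(CCCCCCCCCCCCCCC(=O)CC(=O)CC2=CC(=O)OC(C)(C)O2)c1
F4 | step 5 | 21-[3-(benzyloxy)-5-methoxyphenyl]henicos-1-ene-1,3,5,7-tetrone | O=C=CC(=O)CC(=O)CC(=O)CCCCCCCCCCCCCCc1cc(OC)cc(OCc2ccccc2)c1
F0 | step 3 | none | none
F0 | step 6 | none | none
F5 | step 4 | 4-hydroxy-6-methyl-2H-pyran-2-one | CC1=CC(O)=CC(=O)O1
A1 | alternative 1 | 3-methoxy-5-{14-[3-hydroxy-5-(triisopropylsilyloxy)phenyl]tetradecyl}phenol | COc1cc(O)cc(CCCCCCCCCCCCCCc2cc(O)cc(O[Si](C(C)C)(C(C)C)C(C)C)c2)c1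
A2 | alternative 1 | triisopropyl{3-[14-(3-methoxyphenyl)tetradecyl]phenoxy}silane | COc1cccc(CCCCCCCCCCCCCCc2cccc(O[Si](C(C)C)(C(C)C)C(C)C)c2)c1
A3 | alternative 2 | 2-{5-[3-(benzyloxy)-5-methoxyphenyl]pentyl}-5-{5-[3,5-bis(benzyloxy)phenyl]pentyl}thiophene | COc1cc(OCc2ccccc2)cc(CCCCCc2ccc(CCCCCc3cc(OCc4ccccc4)cc(OCc4ccccc4)c3)s2)c1
A4 | alternative 2 | thiophene | c1ccsc1
A5 | alternative 2 | 1-(benzyloxy)-3-(5-bromopentyl)-5-methoxybenzene | COc1cc(OCc2ccccc2)cc(CCCCCBr)c1
A6 | alternative 2 | 1,3-bis(benzyloxy)-5-(5-bromopentyl)benzene | BrCCCCCc1cc(OCc2ccccc2)cc(OCc2ccccc2)c1
A7 | alternative 3 | 5-{14-[3,5-bis(benzyloxy)phenyl]tetradecyl}cyclohexane-1,3-dione | O=C1CC(=O)CC(CCCCCCCCCCCCCCc2cc(OCc3ccccc3)cc(OCc3ccccc3)c2)C1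
A8 | alternative 3 | (E)-18-[3,5-bis(benzyloxy)phenyl]octadec-3-en-2-one | CC(=O)/C=C/CCCCCCCCCCCCCCc1cc(OCc2ccccc2)cc(OCc2ccccc2)c1
A9 | alternative 3 | dimethyl malonate | COC(=O)CC(=O)OC
A10 | alternative 3 | 5-{14-[3,5-bis(benzyloxy)phenyl]tetradecyl}-3-methoxycyclohex-2-en-1-one | COC1=CC(=O)CC(CCCCCCCCCCCCCCc2cc(OCc3ccccc3)cc(OCc3ccccc3)c2)C1
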